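**Retrosynthetic overview**
- Target ⇐ its 3-O-silyl ether by a final desilylation (no skeletal change).
- Silyl ether ⇐ acyclic (Z)-allylic chloride α,α′-bis(benzoyloxy) ketone: the C1–C6 bond and the C6–O bond are cut together. Forward, an allylic sulfonium ylide adds to the ketone (carbocycle closes first) and the alkoxide then displaces the sulfide (oxirane closes second), in one operation.
- (Z)-Allylic chloride ⇐ ynone dibenzoate (semi-hydrogenation) ⇐ acetonide-protected aldol (silylation, ketal hydrolysis, benzoylation).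
- Aldol ⇐ 2,2-dimethyl-1,3-dioxan-5-one + 4-chlorobut-2-ynal by (R)-proline anti-aldol, which sets C2 and C3; ynal ⇐ 4-chlorobut-2-yn-1-ol.

Assumption: the SMILES is read literally as (1S,2R,3R,6S), with the epoxide oxygen, the 2-benzoate and the 3-hydroxyl on one ring face; carbons carry the target numbering (C1 = epoxide carbon bearing C7H2OBz, C2 = CHOBz, C3 = CHOH, C4=C5, C6 = epoxide CH).

**Step 1**
Reactants: 1 4-chlorobut-2-yn-1-ol
Product: 2 4-chlorobut-2-ynal
Conditions: TEMPO (10 mol%), PhI(OAc)2 (1.1 equiv), CH2Cl2, rt; short silica plug, used at once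
Reagents that add atoms: none
Why: Oxoammonium-mediated (TEMPO/PhI(OAc)2) oxidation of a primary propargylic alcohol stops at the ynal under neutral anhydrous conditions that leave the propargylic chloride untouched.

**Step 2**
Reactants: 2 4-chlorobut-2-ynal; 3 2,2-dimethyl-1,3-dioxan-5-one
Product: 4 (4R)-4-[(1R)-4-chloro-1-hydroxybut-2-yn-1-yl]-2,2-dimethyl-1,3-dioxan-5-one
Conditions: (R)-proline (30 mol%), DMF, 4 °C, 3 d
Reagents that add atoms: none
Why: Proline-catalysed direct aldol reaction (enamine catalysis): the (E)-enamine of 3 adds to the si face of the non-enolisable ynal through the hydrogen-bonded Houk–List transition state, giving the anti aldol and so setting C2 (R) and C3 (R) together, as this ketone does with other aldehydes in organocatalytic ketose syntheses.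

**Step 3**
Reactants: 4 (4R)-4-[(1R)-4-chloro-1-hydroxybut-2-yn-1-yl]-2,2-dimethyl-1,3-dioxan-5-one
Product: 5 (4R)-4-[(1R)-1-(tert-butyldimethylsilyloxy)-4-chlorobut-2-yn-1-yl]-2,2-dimethyl-1,3-dioxan-5-one
Conditions: TBSOTf, 2,6-lutidine, CH2Cl2, −78 °C
Reagents that add atoms: tert-butyldimethylsilyl trifluoromethanesulfonate, CC(C)(C)[Si](C)(C)OS(=O)(=O)C(F)(F)F
Why: Silyl triflate silylation of the secondary hydroxyl at low temperature outruns enol silylation and retro-aldol cleavage, marks O-3 as the oxygen that stays free in the target, and touches no stereocentre.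

**Step 4**
Reactants: 5 (4R)-4-[(1R)-1-(tert-butyldimethylsilyloxy)-4-chlorobut-2-yn-1-yl]-2,2-dimethyl-1,3-dioxan-5-one
Product: 6 (3R,4R)-4-(tert-butyldimethylsilyloxy)-7-chloro-1,3-dihydroxyhept-5-yn-2-one
Conditions: AcOH/THF/H2O (3:1:1), 40 °C
Reagents that add atoms: none
Why: Acid-catalysed ketal hydrolysis cleaves the isopropylidene 1,3-dioxane much faster than the hindered secondary silyl ether, and acidic conditions neither epimerise C2 nor eliminate the β-silyloxy group.

**Step 5**
Reactants: 6 (3R,4R)-4-(tert-butyldimethylsilyloxy)-7-chloro-1,3-dihydroxyhept-5-yn-2-one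
Product: 7 (3R,4R)-4-(tert-butyldimethylsilyloxy)-7-chloro-2-oxohept-5-yne-1,3-diyl dibenzoate
Conditions: BzCl (2.5 equiv), pyridine, DMAP (5 mol%), CH2Cl2, 0 °C
Reagents that add atoms: benzoyl chloride, O=C(Cl)c1ccccc1
Why: Pyridine-mediated acylation (Einhorn conditions) esterifies the two free hydroxyls (O-7 and O-2) while the silyl ether blocks O-3, and the cold, weakly basic medium avoids enolisation and β-elimination.

**Step 6**
Reactants: 7 (3R,4R)-4-(tert-butyldimethylsilyloxy)-7-chloro-2-oxohept-5-yne-1,3-diyl dibenzoate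
Product: 8 (3R,4R,5Z)-4-(tert-butyldimethylsilyloxy)-7-chloro-2-oxohept-5-ene-1,3-diyl dibenzoate
Conditions: H2 (1 atm), Pd/CaCO3 poisoned with Pb(OAc)2, quinoline, EtOAc, rt
Reagents that add atoms: none
Why: Lindlar semi-hydrogenation delivers H2 syn on lead-poisoned palladium and stops at the (Z)-alkene that a six-membered ring requires, while quinoline suppresses over-reduction and C–Cl hydrogenolysis.

**Step 7**
Reactants: 8 (3R,4R,5Z)-4-(tert-butyldimethylsilyloxy)-7-chloro-2-oxohept-5-ene-1,3-diyl dibenzoate; 9 tetrahydrothiophene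
Product: 13 [(1S,2R,3R,6S)-2-(benzoyloxy)-3-(tert-butyldimethylsilyloxy)-7-oxabicyclo[4.1.0]hept-4-en-1-yl]methyl benzoate, via sulfonium chloride 10 (not isolated), via sulfonium ylide 11 (not isolated), via betaine 12 (not isolated)
Conditions: tetrahydrothiophene (3 equiv), NaI (0.1 equiv), MeCN, rt, 16 h; then Cs2CO3 (1.5 equiv), 0 °C to rt
Reagents that add atoms: none
Why: Proposed new method: tetrahydrothiophene displaces the iodide-activated allylic chloride (SN2) to give 10, whose allylic S–CH2 protons are more acidic than the ketone α-protons and are removed by Cs2CO3 to give ylide 11; the ylide carbon C6 adds to the C1 ketone through a six-membered chair-like transition state with the C2 benzoate anti to the forming bond (Felkin–Anh) and the bulky sulfonium on the face away from the C2 and C3 oxygens, and the alkoxide of betaine 12, trans-diaxial to sulfur, displaces tetrahydrothiophene, so carbocycle and cis-fused oxirane form in one flask with C1 (S) and C6 (S) set and the epoxide oxygen syn to the C2 benzoate; the closest known reaction type is the Corey–Chaykovsky epoxidation with allylic sulfonium ylides and its sulfide-mediated intramolecular annulation variants.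

**Step 8**
Reactants: 13 [(1S,2R,3R,6S)-2-(benzoyloxy)-3-(tert-butyldimethylsilyloxy)-7-oxabicyclo[4.1.0]hept-4-en-1-yl]methyl benzoate
Product: 14 [(1S,2R,3R,6S)-2-(benzoyloxy)-3-hydroxy-7-oxabicyclo[4.1.0]hept-4-en-1-yl]methyl benzoate
Conditions: HF·pyridine, pyridine, THF, 0 °C to rt
Reagents that add atoms: none
Why: Fluoride-mediated desilylation with pyridine-buffered HF cleaves the Si–O bond under nearly neutral conditions, so the vinyl epoxide is not opened, the cis-vicinal benzoate does not migrate and no stereocentre is touched.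

**Compound list**
1 | 4-chlorobut-2-yn-1-ol | OCC#CCCl | starting material
2 | 4-chlorobut-2-ynal | O=CC#CCCl | intermediate
3 | 2,2-dimethyl-1,3-dioxan-5-one | CC1(C)OCC(=O)CO1 | starting material
4 | (4R)-4-[(1R)-4-chloro-1-hydroxybut-2-yn-1-yl]-2,2-dimethyl-1,3-dioxan-5-one | ClCC#C[C@@H](O)[C@H]1OC(C)(C)OCC1=O | intermediate
5 | (4R)-4-[(1R)-1-(tert-butyldimethylsilyloxy)-4-chlorobut-2-yn-1-yl]-2,2-dimethyl-1,3-dioxan-5-one | ClCC#C[C@@H](O[Si](C)(C)C(C)(C)C)[C@H]1OC(C)(C)OCC1=O | intermediate
6 | (3R,4R)-4-(tert-butyldimethylsilyloxy)-7-chloro-1,3-dihydroxyhept-5-yn-2-one | ClCC#C[C@@H](O[Si](C)(C)C(C)(C)C)[C@H](C(=O)CO)O | intermediate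
7 | (3R,4R)-4-(tert-butyldimethylsilyloxy)-7-chloro-2-oxohept-5-yne-1,3-diyl dibenzoate | ClCC#C[C@@H](O[Si](C)(C)C(C)(C)C)[C@H](C(=O)COC(=O)c1ccccc1)OC(=O)c1ccccc1 | intermediate
8 | (3R,4R,5Z)-4-(tert-butyldimethylsilyloxy)-7-chloro-2-oxohept-5-ene-1,3-diyl dibenzoate | ClC/C=C\[C@@H](O[Si](C)(C)C(C)(C)C)[C@H](C(=O)COC(=O)c1ccccc1)OC(=O)c1ccccc1 | intermediate
9 | tetrahydrothiophene | C1CCSC1 | starting material
10 | 1-[(2Z,4R,5R)-5,7-bis(benzoyloxy)-4-(tert-butyldimethylsilyloxy)-6-oxohept-2-en-1-yl]tetrahydrothiophenium chloride | [Cl-].C1CC[S+](C1)C/C=C\[C@@H](O[Si](C)(C)C(C)(C)C)[C@H](C(=O)COC(=O)c1ccccc1)OC(=O)c1ccccc1 | intermediate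
11 | sulfonium ylide of 10 (carbanion at the S-bound allylic carbon, Z-alkene, 4R,5R) | C1CC[S+](C1)[CH-]/C=C\[C@@H](O[Si](C)(C)C(C)(C)C)[C@H](C(=O)COC(=O)c1ccccc1)OC(=O)c1ccccc1 | intermediate
12 | betaine: 1-(benzoyloxymethyl)-2-benzoyloxy-3-silyloxy-6-(tetrahydrothiophenium-1-yl)cyclohex-4-en-1-olate, O− cis to the C2 and C3 oxygens and trans to sulfur | O=C(OC[C@]1([O-])[C@H]([S+]2CCCC2)C=C[C@@H](O[Si](C)(C)C(C)(C)C)[C@H]1OC(=O)c1ccccc1)c1ccccc1 | intermediate
13 | [(1S,2R,3R,6S)-2-(benzoyloxy)-3-(tert-butyldimethylsilyloxy)-7-oxabicyclo[4.1.0]hept-4-en-1-yl]methyl benzoate | O=C(OC[C@]12O[C@H]1C=C[C@@H](O[Si](C)(C)C(C)(C)C)[C@H]2OC(=O)c1ccccc1)c1ccccc1 | intermediate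
14 | [(1S,2R,3R,6S)-2-(benzoyloxy)-3-hydroxy-7-oxabicyclo[4.1.0]hept-4-en-1-yl]methyl benzoate | O=C(OC[C@]12O[C@H]1C=C[C@@H](O)[C@H]2OC(=O)c1ccccc1)c1ccccc1 | target

**Totals**
Total step count: 8. Longest linear sequence: 8 steps (1 to 14).

**Steps most likely to fail, with fallbacks**

Step 7 (ring closure). The carbonate may enolise the α-benzoyloxy ketone (epimerisation at C2, loss of the β-silyloxy group) instead of forming the ylide, and the facial selectivity at the ketone is unproven. The fallback sets out from 8 and makes the rings one after the other. PPh3 with catalytic NaI in MeCN gives the allyltriphenylphosphonium chloride F3. K2CO3 with 18-crown-6 in CH2Cl2 then drives an intramolecular Wittig reaction with the ketone to the cyclohexa-1,3-diene F4. N-Bromosuccinimide in wet THF at 0 °C brominates the trisubstituted alkene from the face opposite the two allylic oxygen substituents, with water entering trans at allylic C6, to give the trans-bromohydrin F5. K2CO3 in acetone closes the oxirane with inversion at C1, which places the epoxide oxygen on the face of the C2 and C3 oxygens; the fallback comes back to the route at 13.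

Step 2 (aldol). Proline may add to the ynal or be alkylated by the propargylic chloride, and an unbranched acceptor may give a lower anti/syn ratio. The fallback sets out from 3 and replaces enamine catalysis by an auxiliary-controlled azaenolate aldol. Condensation of 3 with (R)-1-amino-2-(methoxymethyl)pyrrolidine gives the RAMP hydrazone F1. Deprotonation with t-BuLi in THF at −78 °C and addition of 2 at −100 °C gives the anti β-hydroxy hydrazone F2, with the auxiliary fixing C2 as (S). Two-phase cleavage with aqueous oxalic acid and ether returns to the route at 4.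

Step 8 (desilylation). The vinyl epoxide may open under HF, or the benzoate may migrate to the freed hydroxyl. The fallback sets out from 8 and removes the silyl group before any epoxide exists. HF·pyridine with pyridine in THF gives the free alcohol F6. Tetrahydrothiophene with catalytic NaI converts it into the sulfonium chloride F7, and Cs2CO3 at −20 °C closes both rings as in step 7; the hydroxyl, 1,3-syn to the developing alkoxide, can hydrogen-bond to it and favour the all-cis product. The fallback comes back to the route at 14.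

**Further compounds**
F1 | step 2 | 2,2-dimethyl-1,3-dioxan-5-one (R)-1-amino-2-(methoxymethyl)pyrrolidine hydrazone | CC1(C)OCC(=NN2CCC[C@@H]2COC)CO1
F2 | step 2 | RAMP hydrazone of (4R)-4-[(1R)-4-chloro-1-hydroxybut-2-yn-1-yl]-2,2-dimethyl-1,3-dioxan-5-one | ClCC#C[C@@H](O)[C@H]1OC(C)(C)OCC1=NN1CCC[C@@H]1COC
F3 | step 7 | [(2Z,4R,5R)-5,7-bis(benzoyloxy)-4-(tert-butyldimethylsilyloxy)-6-oxohept-2-en-1-yl]triphenylphosphonium chloride | [Cl-].c1ccccc1[P+](c1ccccc1)(c1ccccc1)C/C=C\[C@@H](O[Si](C)(C)C(C)(C)C)[C@H](C(=O)COC(=O)c1ccccc1)OC(=O)c1ccccc1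
F4 | step 7 | [(5R,6S)-6-(benzoyloxy)-5-(tert-butyldimethylsilyloxy)cyclohexa-1,3-dien-1-yl]methyl benzoate | O=C(OCC1=CC=C[C@@H](O[Si](C)(C)C(C)(C)C)[C@H]1OC(=O)c1ccccc1)c1ccccc1
F5 | step 7 | [1-bromo-6-(benzoyloxy)-2-hydroxy-5-(tert-butyldimethylsilyloxy)cyclohex-3-en-1-yl]methyl benzoate, Br trans to the 2-OH, 5-OSi and 6-OBz groups, which are mutually cis | O=C(OC[C@@]1(Br)[C@@H](O)C=C[C@@H](O[Si](C)(C)C(C)(C)C)[C@H]1OC(=O)c1ccccc1)c1ccccc1
F6 | step 8 | (3R,4R,5Z)-7-chloro-4-hydroxy-2-oxohept-5-ene-1,3-diyl dibenzoate | ClC/C=C\[C@@H](O)[C@H](C(=O)COC(=O)c1ccccc1)OC(=O)c1ccccc1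
F7 | step 8 | 1-[(2Z,4R,5R)-5,7-bis(benzoyloxy)-4-hydroxy-6-oxohept-2-en-1-yl]tetrahydrothiophenium chloride | [Cl-].C1CC[S+](C1)C/C=C\[C@@H](O)[C@H](C(=O)COC(=O)c1ccccc1)OC(=O)c1ccccc1
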